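**Strategy.** Everything rests on closing ring B at C5–C6: C5 is the quaternary ring-fusion carbon of rings A and B that carries the angular methyl C14, and C6 is the ring-B methylene next to C7. Iron-hydride hydrogen-atom transfer to an exocyclic C5=C14 methylene on a finished ring A gives the tertiary C5 radical, which adds 6-endo to the α-methylene (C6) of a Baylis–Hillman-type enone whose acetyl group is the latent isopropenyl unit. One operation creates the angular methyl, the quaternary centre, the trans ring fusion and the C7 stereocentre, relayed from C9 and C10. The precursor is a methylenecyclohexane bearing the senecioate and an oxygenated enone side chain.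

Key step: step 10

Remark (numbering): eremophilane numbering is used throughout. Ring A = C1, C2, C3, C4, C5, C10; ring B = C5 to C10; C14 = methyl on C5; C15 = methyl on C4; C11 to C13 = isopropenyl on C7.

Assumption: the catalyst enantiomers written in steps 1 and 5 are those taken to give the drawn configurations; if the sense of induction is opposite, the antipodal catalyst is used.

**Step 1**
Reactants: 1 2-methylcyclohex-2-en-1-one
Product: 2 (R)-2-methylcyclohex-2-en-1-ol
Conditions: (S)-1-methyl-3,3-diphenyl-tetrahydro-1H,3H-pyrrolo[1,2-c][1,3,2]oxazaborole (10 mol %), BH3·SMe2, THF, −20 °C; MeOH quench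
Reagents that add atoms: none
Why: Corey–Bakshi–Shibata reduction delivers hydride 1,2 to the enone with the methyl-substituted alkene as the large group, setting the carbinol (future C5) as a temporary stereochemical anchor.

**Step 2**
Reactants: 2 (R)-2-methylcyclohex-2-en-1-ol
Product: 4 (1R,3R)-2-methylcyclohexane-1,3-diol, via bis(9-BBN) adduct 3 (not isolated)
Conditions: 9-borabicyclo[3.3.1]nonane (2.5 equiv), THF, 0 to 65 °C; then NaOH, H2O2, 0 °C to rt
Reagents that add atoms: hydrogen peroxide, OO
Why: Hydroboration–oxidation puts boron on the less substituted alkene carbon (C3) anti to the pseudoaxial O-borinate and hydrogen syn to boron at C4, so C3–OH and the C4 methyl are necessarily trans and their absolute sense is relayed from the carbinol.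

**Step 3**
Reactants: 4 (1R,3R)-2-methylcyclohexane-1,3-diol; 5 3-methylbut-2-enoyl chloride
Product: 7 (1R,2S)-2-methyl-3-oxocyclohexyl 3-methylbut-2-enoate, via hydroxy ester 6 (not isolated)
Conditions: 5 (1.05 equiv), pyridine, CH2Cl2, −20 °C; then Dess–Martin periodinane, 0 °C to rt
Reagents that add atoms: 3-methylbut-2-enoyl chloride, CC(C)=CC(Cl)=O
Why: Selective acylation of the equatorial hydroxyl (trans to the methyl) over the axial one, then Dess–Martin oxidation of the remaining axial alcohol under non-epimerising conditions, should give the trans β-acyloxy ketone with C3 and C4 fixed.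

**Step 4**
Reactants: 7 (1R,2S)-2-methyl-3-oxocyclohexyl 3-methylbut-2-enoate; 8 2,2-dimethoxyacetaldehyde
Product: 11 (1R,2S,4E)-4-(2,2-dimethoxyethylidene)-2-methyl-3-oxocyclohexyl 3-methylbut-2-enoate, via aldol adduct 9 (not isolated), via mesylate 10 (not isolated)
Conditions: LiHMDS, THF, −78 °C; 8 (anhydrous); then MsCl, Et3N, −78 to 23 °C
Reagents that add atoms: 2,2-dimethoxyacetaldehyde, COC(OC)C=O
Why: Kinetic deprotonation at the less substituted methylene (C10), aldol addition and mesylation/E1cB elimination (aldol condensation) should give the thermodynamically preferred E exocyclic enone without touching C4 or the β-acyloxy group.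

**Step 5**
Reactants: 11 the E exocyclic enone; 12 bis(pinacolato)diboron
Product: 14 (1R,2S,4S)-4-[(1S)-1-hydroxy-2,2-dimethoxyethyl]-2-methyl-3-oxocyclohexyl 3-methylbut-2-enoate, via boronate 13 (not isolated)
Conditions: CuCl (5 mol %), (R)-1-[(S)-2-(diphenylphosphino)ferrocenyl]ethyldicyclohexylphosphine (6 mol %), NaOt-Bu (5 mol %), MeOH (2 equiv), THF, rt; then NaBO3·4H2O, THF/H2O, rt
Reagents that add atoms: sodium perborate, [Na+].[Na+].O[B-]1(O)OO[B-](O)(O)OO1
Why: Copper-catalysed enantioselective conjugate borylation lets the ligand choose the face at C9, the enolate is protonated at C10 anti to the C4 methyl so that the side chain ends cis to it (all-equatorial ring A), and perborate oxidation replaces boron by hydroxyl with retention.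

**Step 6**
Reactants: 14 the β-hydroxy ketone
Product: 15 (1R,2R,4R)-4-[(1S)-1-hydroxy-2,2-dimethoxyethyl]-2-methyl-3-methylidenecyclohexyl 3-methylbut-2-enoate
Conditions: CH2Br2, Zn, TiCl4 (preformed Lombardo reagent), THF/CH2Cl2, 0 °C to rt
Reagents that add atoms: dibromomethane, BrCBr
Why: Lombardo methylenation, a non-basic titanium–zinc carbenoid olefination, should convert the hindered enolisable ketone into the exocyclic C5 methylene without epimerising C4 or C10 and without touching ester or acetal.

**Step 7**
Reactants: 15 the methylidene alcohol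
Product: 16 the C9 tert-butyldimethylsilyl ether of 15
Conditions: TBSCl, imidazole, DMAP (cat.), DMF, 40 °C
Reagents that add atoms: tert-butyldimethylsilyl chloride, CC(C)(C)[Si](C)(C)Cl
Why: Standard silylation protects the C9 hydroxyl so that it stays distinct from the C8 hydroxyl made in step 9.

**Step 8**
Reactants: 16 the silyl ether acetal
Product: 18 (1R,2R,4R)-4-[(1S)-1-[(tert-butyldimethylsilyl)oxy]-2-oxoethyl]-2-methyl-3-methylidenecyclohexyl 3-methylbut-2-enoate, via collidinium salt 17 (not isolated)
Conditions: TESOTf, 2,4,6-collidine, CH2Cl2, 0 °C; then H2O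
Reagents that add atoms: water, O
Why: Silyl triflate–collidine cleavage of the dimethyl acetal goes through a collidinium intermediate that water hydrolyses, freeing the aldehyde without protic acid that would remove the silyl ether or isomerise the exocyclic alkene.

**Step 9**
Reactants: 18 the α-silyloxy aldehyde; 19 but-3-yn-2-one
Product: 21 (1R,2R,4R)-4-[(1S)-1-[(tert-butyldimethylsilyl)oxy]-2-hydroxy-3-methylidene-4-oxopentyl]-2-methyl-3-methylidenecyclohexyl 3-methylbut-2-enoate (C8 epimer mixture), via aluminium allenolate 20 (not isolated)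
Conditions: 19, i-Bu2AlH, HMPA, THF, 0 °C; then 18, −78 to 0 °C; aqueous potassium sodium tartrate
Reagents that add atoms: but-3-yn-2-one, CC(=O)C#C
Why: Conjugate hydroalumination of the ynone gives an aluminium allenolate that adds through its α-carbon to the aldehyde (vinylalumination route to Morita–Baylis–Hillman adducts) under non-basic conditions that preserve C9; the new C8 carbinol (Felkin–Anh epimer expected to predominate) is left uncontrolled because step 12 oxidises it.

**Step 10**
Reactants: 21 the Baylis–Hillman-type enone with the exocyclic C5 methylene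
Product: 22 (3R,4R,5R,7R,9S,10R)-7-acetyl-9-[(tert-butyldimethylsilyl)oxy]-8-hydroxy-4,5-dimethyl-trans-decalin-3-yl 3-methylbut-2-enoate (C8 epimer mixture)
Conditions: Fe(acac)3 (0.5 equiv), PhSiH3 (2.5 equiv), EtOH/ethylene glycol (5:1), 60 °C
Reagents that add atoms: none
Why: Fe(acac)3 and PhSiH3 generate an iron hydride that transfers a hydrogen atom to the terminal carbon of the electron-rich exocyclic C5=C14 alkene, giving the angular methyl and a tertiary C5 radical that adds to C6, the unsubstituted β-carbon of the enone; the α-acyl radical at C7 is then reduced to the iron enolate and protonated by ethanol. The closest known reaction type is the iron-mediated reductive olefin–enone coupling (hydrogen-atom-transfer-initiated Giese cyclisation) used intramolecularly to form quaternary carbons. Ring B closes in the 6-endo-trig mode, because the nucleophilic tertiary radical attacks the terminal acceptor carbon, whereas the 5-exo path would attack the substituted α-carbon and leave a primary radical. C5 is controlled by a chair-like transition state on the all-equatorial ring A in which the C10 tether and the C9 silyloxy group stay equatorial, so C6 bonds equatorially and the new methyl is axial (trans fusion, as in radical polyene bicyclisations); the cis-fused alternative would force the C9 silyloxy group axial and syn to that methyl. C7 is set by protonation of the exocyclic enolate to the equatorial acetyl epimer, which avoids a syn-axial clash with the angular methyl and is also thermodynamically preferred; the uncontrolled C8 carbinol does not matter. The step needs hydrogen-atom transfer to the 1,1-disubstituted alkene rather than to the enone or the senecioate, which the electron-rich, unhindered character of that alkene secures.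

**Step 11**
Reactants: 22 the acetyl decalin
Product: 23 (3R,4R,5R,7S,9S,10R)-9-[(tert-butyldimethylsilyl)oxy]-8-hydroxy-4,5-dimethyl-7-(prop-1-en-2-yl)-trans-decalin-3-yl 3-methylbut-2-enoate (C8 epimer mixture)
Conditions: CH2Br2, Zn, TiCl4 (preformed Lombardo reagent), THF/CH2Cl2, 0 °C to rt
Reagents that add atoms: dibromomethane, BrCBr
Why: Lombardo methylenation turns the methyl ketone into the isopropenyl group under non-basic conditions, so C7 and the β-hydroxy ketone are not exposed to epimerisation or retro-aldol cleavage.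

**Step 12**
Reactants: 23 the C8 alcohol
Product: 24 (3R,4R,5R,7S,9S,10R)-9-[(tert-butyldimethylsilyl)oxy]-4,5-dimethyl-8-oxo-7-(prop-1-en-2-yl)-trans-decalin-3-yl 3-methylbut-2-enoate
Conditions: Dess–Martin periodinane, NaHCO3, CH2Cl2, 0 °C to rt
Reagents that add atoms: none
Why: Dess–Martin oxidation of the C8 alcohol (both epimers converge) gives the ketone under buffered conditions that should neither move the β,γ-double bond into conjugation nor epimerise C7 or C9.

**Step 13**
Reactants: 24 the α-silyloxy ketone
Product: 25 (3R,4R,5R,7S,9S,10R)-9-hydroxy-4,5-dimethyl-8-oxo-7-(prop-1-en-2-yl)-trans-decalin-3-yl 3-methylbut-2-enoate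
Conditions: HF·pyridine, pyridine, THF, 0 °C to rt
Reagents that add atoms: none
Why: Buffered fluoride desilylation frees the C9 α-ketol without base that could epimerise it or isomerise the isopropenyl ketone.

**Step 14**
Reactants: 25 the α-hydroxy ketone; 26 (E)-2-methylbut-2-enoyl chloride
Product: 27 (1S,3S,4aR,5R,6R,8aR)-4a,5-dimethyl-6-[(3-methylbut-2-enoyl)oxy]-2-oxo-3-(prop-1-en-2-yl)decahydronaphthalen-1-yl (2E)-2-methylbut-2-enoate (target)
Conditions: 26, pyridine, DMAP (cat.), CH2Cl2, 0 °C to rt
Reagents that add atoms: (E)-2-methylbut-2-enoyl chloride, C/C=C(\C)C(Cl)=O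
Why: Acylation of the equatorial α-ketol hydroxyl installs the tiglate, whose E geometry is the thermodynamically stable one and should be retained.

**Compound list**

1 | 2-methylcyclohex-2-en-1-one | CC1=CCCCC1=O | starting material
2 | (R)-2-methylcyclohex-2-en-1-ol | CC1=CCCC[C@H]1O | intermediate
3 | bis(9-BBN) adduct of 2: O-borinate at C5, 9-BBN-alkyl at C3 (boron anti to oxygen, trans to the methyl) | O(B1C2CCCC1CCC2)[C@H]1[C@@H](C)[C@H](B2C3CCCC2CCC3)CCC1 | intermediate (not isolated)
4 | (1R,3R)-2-methylcyclohexane-1,3-diol (one hydroxyl cis, one trans to the methyl) | O[C@H]1C(C)[C@H](O)CCC1 | intermediate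
5 | 3-methylbut-2-enoyl chloride | CC(C)=CC(Cl)=O | starting material
6 | (1R,2R,3R)-3-hydroxy-2-methylcyclohexyl 3-methylbut-2-enoate (ester trans, hydroxyl cis to the methyl) | O[C@H]1[C@@H](C)[C@H](OC(=O)C=C(C)C)CCC1 | intermediate (not isolated)
7 | (1R,2S)-2-methyl-3-oxocyclohexyl 3-methylbut-2-enoate | O=C1[C@@H](C)[C@H](OC(=O)C=C(C)C)CCC1 | intermediate
8 | 2,2-dimethoxyacetaldehyde | COC(OC)C=O | starting material
9 | aldol adduct of 7 at C10 (formed as lithium alkoxide; C9/C10 diastereomer mixture) | O=C1[C@@H](C)[C@H](OC(=O)C=C(C)C)CCC1C(O)C(OC)OC | intermediate (not isolated)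
10 | methanesulfonate of 9 | O=C1[C@@H](C)[C@H](OC(=O)C=C(C)C)CCC1C(OS(C)(=O)=O)C(OC)OC | intermediate (not isolated)
11 | (1R,2S,4E)-4-(2,2-dimethoxyethylidene)-2-methyl-3-oxocyclohexyl 3-methylbut-2-enoate | O=C1[C@@H](C)[C@H](OC(=O)C=C(C)C)CC/C1=C\C(OC)OC | intermediate
12 | bis(pinacolato)diboron | CC1(C)OB(OC1(C)C)B1OC(C)(C)C(C)(C)O1 | starting material
13 | (1R,2S,4S)-4-[(1S)-2,2-dimethoxy-1-(4,4,5,5-tetramethyl-1,3,2-dioxaborolan-2-yl)ethyl]-2-methyl-3-oxocyclohexyl 3-methylbut-2-enoate | O=C1[C@@H](C)[C@H](OC(=O)C=C(C)C)CC[C@H]1[C@H](B2OC(C)(C)C(C)(C)O2)C(OC)OC | intermediate (not isolated)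
14 | (1R,2S,4S)-4-[(1S)-1-hydroxy-2,2-dimethoxyethyl]-2-methyl-3-oxocyclohexyl 3-methylbut-2-enoate (all ring substituents equatorial) | O=C1[C@@H](C)[C@H](OC(=O)C=C(C)C)CC[C@H]1[C@H](O)C(OC)OC | intermediate
15 | (1R,2R,4R)-4-[(1S)-1-hydroxy-2,2-dimethoxyethyl]-2-methyl-3-methylidenecyclohexyl 3-methylbut-2-enoate | C=C1[C@@H](C)[C@H](OC(=O)C=C(C)C)CC[C@H]1[C@H](O)C(OC)OC | intermediate
16 | (1R,2R,4R)-4-[(1S)-1-[(tert-butyldimethylsilyl)oxy]-2,2-dimethoxyethyl]-2-methyl-3-methylidenecyclohexyl 3-methylbut-2-enoate | C=C1[C@@H](C)[C@H](OC(=O)C=C(C)C)CC[C@H]1[C@H](O[Si](C)(C)C(C)(C)C)C(OC)OC | intermediate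
17 | N-(1-methoxyalkyl)-2,4,6-trimethylpyridinium triflate derived from 16 (C8 epimer mixture) | C=C1[C@@H](C)[C@H](OC(=O)C=C(C)C)CC[C@H]1[C@H](O[Si](C)(C)C(C)(C)C)C(OC)[n+]1c(C)cc(C)cc1C.[O-]S(=O)(=O)C(F)(F)F | intermediate (not isolated)
18 | (1R,2R,4R)-4-[(1S)-1-[(tert-butyldimethylsilyl)oxy]-2-oxoethyl]-2-methyl-3-methylidenecyclohexyl 3-methylbut-2-enoate | C=C1[C@@H](C)[C@H](OC(=O)C=C(C)C)CC[C@H]1[C@H](O[Si](C)(C)C(C)(C)C)C=O | intermediate
19 | but-3-yn-2-one | CC(=O)C#C | starting material
20 | diisobutylaluminium allenolate of but-3-yn-2-one | C=C=C(C)O[Al](CC(C)C)CC(C)C | intermediate (not isolated)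
21 | (1R,2R,4R)-4-[(1S)-1-[(tert-butyldimethylsilyl)oxy]-2-hydroxy-3-methylidene-4-oxopentyl]-2-methyl-3-methylidenecyclohexyl 3-methylbut-2-enoate (C8 epimer mixture, configuration at that carbon not drawn) | C=C1[C@@H](C)[C@H](OC(=O)C=C(C)C)CC[C@H]1[C@H](O[Si](C)(C)C(C)(C)C)C(O)C(=C)C(C)=O | intermediate
22 | (3R,4R,5R,7R,9S,10R)-7-acetyl-9-[(tert-butyldimethylsilyl)oxy]-8-hydroxy-4,5-dimethyl-trans-decalin-3-yl 3-methylbut-2-enoate (C8 epimer mixture) | CC(=O)[C@@H]1C[C@]2(C)[C@@H](C)[C@H](OC(=O)C=C(C)C)CC[C@H]2[C@H](O[Si](C)(C)C(C)(C)C)C1O | intermediate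
23 | (3R,4R,5R,7S,9S,10R)-9-[(tert-butyldimethylsilyl)oxy]-8-hydroxy-4,5-dimethyl-7-(prop-1-en-2-yl)-trans-decalin-3-yl 3-methylbut-2-enoate (C8 epimer mixture) | C=C(C)[C@@H]1C[C@]2(C)[C@@H](C)[C@H](OC(=O)C=C(C)C)CC[C@H]2[C@H](O[Si](C)(C)C(C)(C)C)C1O | intermediate
24 | (3R,4R,5R,7S,9S,10R)-9-[(tert-butyldimethylsilyl)oxy]-4,5-dimethyl-8-oxo-7-(prop-1-en-2-yl)-trans-decalin-3-yl 3-methylbut-2-enoate | C=C(C)[C@@H]1C[C@]2(C)[C@@H](C)[C@H](OC(=O)C=C(C)C)CC[C@H]2[C@H](O[Si](C)(C)C(C)(C)C)C1=O | intermediate
25 | (3R,4R,5R,7S,9S,10R)-9-hydroxy-4,5-dimethyl-8-oxo-7-(prop-1-en-2-yl)-trans-decalin-3-yl 3-methylbut-2-enoate | C=C(C)[C@@H]1C[C@]2(C)[C@@H](C)[C@H](OC(=O)C=C(C)C)CC[C@H]2[C@H](O)C1=O | intermediate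
26 | (E)-2-methylbut-2-enoyl chloride (tigloyl chloride) | C/C=C(\C)C(Cl)=O | starting material
27 | (1S,3S,4aR,5R,6R,8aR)-4a,5-dimethyl-6-[(3-methylbut-2-enoyl)oxy]-2-oxo-3-(prop-1-en-2-yl)decahydronaphthalen-1-yl (2E)-2-methylbut-2-enoate; in eremophilane numbering 3R,4R,5R,7S,9S,10R | C=C(C)[C@@H]1C[C@]2(C)[C@@H](C)[C@H](OC(=O)C=C(C)C)CC[C@H]2[C@H](OC(=O)/C(C)=C/C)C1=O | target

Total step count: 14. Longest linear sequence: 14 steps (1 to 27).

**Steps most likely to fail, with fallbacks**

1. Step 10. The iron hydride may transfer hydrogen to the enone, or the tertiary radical may be quenched before it closes the ring, so that reduction outruns cyclisation. The fallback sets out from 16 and generates the radical from a halide after the alkene has been hydrohalogenated in the absence of any enone. Markovnikov hydrobromination of 16 by cobalt-mediated hydrogen-atom transfer (Co(acac)2, t-BuOOH, Et3SiH, TsBr) would give the tertiary C5 bromide F1. Acetal cleavage as in step 8 would give the bromo aldehyde F2, and vinylalumination as in step 9 the bromo enone F3. Slow addition of Bu3SnH with AIBN in benzene at 80 °C would then abstract bromine, form the same C5 radical and close ring B by Giese cyclisation, coming back to the route at 22.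

2. Step 5. Facial selectivity at C9 may be poor in a mismatched catalyst–substrate pairing, or the alkoxide may cause loss of the β-acyloxy group or epimerisation at C4. The fallback sets out from 11 and introduces the C9 oxygen by epoxidation instead of boron addition. Catalytic asymmetric nucleophilic epoxidation of the E-enone (La(Oi-Pr)3, (R)-BINOL, Ph3As=O, t-BuOOH, 4 Å molecular sieves, THF) would give the spiro epoxy ketone F4. SmI2 in THF/MeOH at −78 °C would cleave the Cα–O bond and the samarium enolate would be protonated at C10 anti to the C4 methyl, coming back to the route at 14.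

3. Step 9. Residual aluminium hydride may reduce the aldehyde, or the aluminium alkoxide stage may cause silyl migration or loss of the C9 configuration. The fallback sets out from 18 and uses a chromium-mediated coupling. Nozaki–Hiyama–Kishi reaction of 18 with 2-(1-bromoethenyl)-2-methyl-1,3-dioxolane (CrCl2, NiCl2 cat., DMF) would give the allylic alcohol ketal F5. Mild ketal hydrolysis (PPTS, acetone/H2O) would unmask the enone, coming back to the route at 21.

**Further compounds**

F1 | step 10 | tertiary C5 bromide from 16 (C5 epimer mixture) | CC1(Br)[C@@H](C)[C@H](OC(=O)C=C(C)C)CC[C@H]1[C@H](O[Si](C)(C)C(C)(C)C)C(OC)OC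
F2 | step 10 | bromo aldehyde from F1 | CC1(Br)[C@@H](C)[C@H](OC(=O)C=C(C)C)CC[C@H]1[C@H](O[Si](C)(C)C(C)(C)C)C=O
F3 | step 10 | bromo Baylis–Hillman-type enone from F2 (C5 and C8 epimer mixture) | CC1(Br)[C@@H](C)[C@H](OC(=O)C=C(C)C)CC[C@H]1[C@H](O[Si](C)(C)C(C)(C)C)C(O)C(=C)C(C)=O
F4 | step 5 | spiro epoxy ketone from 11 (oxirane on C9–C10, C9 configured as in 14) | O=C1[C@@H](C)[C@H](OC(=O)C=C(C)C)CC[C@@]12O[C@@H]2C(OC)OC
F5 | step 9 | allylic alcohol with the acetyl group masked as its ethylene ketal (C8 epimer mixture) | C=C1[C@@H](C)[C@H](OC(=O)C=C(C)C)CC[C@H]1[C@H](O[Si](C)(C)C(C)(C)C)C(O)C(=C)C1(C)OCCO1
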